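**Plan**

1. Retrosynthesis: remove the C1/C10 epoxide oxygen, the C8 methacrylate, the C13 methylene and the O6–C12 lactone bond, and replace C8–O by C8–Si. Then cut C8–C9 while re-joining C1–C6 (retro oxy-Cope) to reach cyclohexenol 14. Its side chains are cut at C7–C11, C6–C7 and C1–C10 back to a quinone monoketal.
2. Enabling feature: in the ten-membered ring the C6 oxygen and the E C1=C10 alkene are 1,5-related through C7–C8–C9, and the only cis ring alkene (C4=C5) lies in the chain C1–C2–C3–C4=C5–C6. That chain can therefore be closed to a cyclohexene, where the alkene is necessarily cis, carrying isopropenyl (C9, C10, C14) on C1 and a vinyl unit (C7, C8) on C6.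
3. Forward order: six-membered ring (from an arene), then the ten-membered ring by four-carbon ring expansion (step 8), then the γ-lactone (step 10), then the epoxide (step 15).
4. Stereochemistry: C1 (temporary) from Rh/(R)-BINAP conjugate addition, C3 from CBS reduction; C1 is transferred to C8 through the chair transition state. C7 and C6 follow by peripheral attack on the ring-expanded enolate and ketone, and C1/C10 by peripheral epoxidation of the E alkene.

Key step: step 8

Remark: 2-(hydroxymethyl)-4-methoxyphenol (1) is taken to be a catalogue compound. Labels C1–C15 are the germacrane numbers of the target (O6–C12 lactone, C8 ester, C1/C10 epoxide, C14 = methyl on C10, C15 = CH2OH on C4); α/β refer to the usual germacranolide drawing (H-7 is α throughout).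

Step 1
Reactants: 1 2-(hydroxymethyl)-4-methoxyphenol
Product: 2 2-(hydroxymethyl)-4,4-dimethoxycyclohexa-2,5-dien-1-one
Conditions: PhI(OAc)2 (1.1 equiv), MeOH, 0 °C
Reagents that add atoms: methanol (CO)
Why: Hypervalent-iodine oxidative dearomatisation of a p-methoxyphenol: the phenoxenium ion is trapped by methanol at the methoxy-bearing para carbon to give the quinone monoketal, the primary alcohol is not oxidised without a nitroxyl catalyst, and no stereocentre is formed.

Step 2
Reactants: 2 2-(hydroxymethyl)-4,4-dimethoxycyclohexa-2,5-dien-1-one; 3 isopropenylboronic acid pinacol ester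
Product: 4 (5R)-2-(hydroxymethyl)-4,4-dimethoxy-5-(prop-1-en-2-yl)cyclohex-2-en-1-one
Conditions: [Rh(cod)OH]2 (2.5 mol %), (R)-BINAP (6 mol %), 3 (2 equiv), dioxane/H2O 10:1, 40 °C
Reagents that add atoms: none
Why: Hayashi–Miyaura Rh-catalysed asymmetric 1,4-addition: the alkenylrhodium adds only to the unsubstituted enone (the α-hydroxymethyl enone inserts far more slowly), and the (R)-BINAP–Rh face selection known for cyclohex-2-enone should give the 5R centre (C1 of the target numbering) next to the ketal carbon.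

Step 3
Reactants: 4 (5R)-2-(hydroxymethyl)-4,4-dimethoxy-5-(prop-1-en-2-yl)cyclohex-2-en-1-one
Product: 5 (1S,5R)-2-(hydroxymethyl)-4,4-dimethoxy-5-(prop-1-en-2-yl)cyclohex-2-en-1-ol
Conditions: (R)-Me-CBS (0.2 equiv), catecholborane (2.5 equiv), toluene, −78 °C; aqueous work-up
Reagents that add atoms: none
Why: Corey–Bakshi–Shibata reduction: the carbonyl is flanked by an α-branched alkenyl carbon (large) and a CH2 (small), so the (R)-oxazaborolidine should deliver hydride under reagent control to give the 1S allylic alcohol (C3 of the target), trans to isopropenyl, and catecholborane leaves the isopropenyl alkene untouched.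

Step 4
Reactants: 5 (1S,5R)-2-(hydroxymethyl)-4,4-dimethoxy-5-(prop-1-en-2-yl)cyclohex-2-en-1-ol
Product: 6 (7R,8aS)-2,2-dimethyl-7-(prop-1-en-2-yl)-7,8-dihydro-4H-1,3-benzodioxin-6(8aH)-one
Conditions: Me2C(OMe)2, PPTS (cat.), acetone, rt; then H2O (few equiv)
Reagents that add atoms: 2,2-dimethoxypropane (COC(C)(C)OC); water (O)
Why: Acid-catalysed acetal exchange: the 1,3-diol closes the six-membered isopropylidene acetal and the allylic dimethyl ketal is hydrolysed under the same mild acid (PPTS should not enolise the new ketone, so C7 is kept); the acetonide also holds C8a–O pseudo-equatorial, which places the trans isopropenyl group pseudo-axial.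

Step 5
Reactants: 7 benzylchlorodimethylsilane; 8 ethynylmagnesium bromide
Product: 9 benzyl(ethynyl)dimethylsilane
Conditions: THF, 0 °C to rt
Reagents that add atoms: none
Why: Substitution at silicon by an alkynyl Grignard reagent; the benzyldimethylsilyl group is chosen because it survives organometallic bases and hydride yet is unmasked by fluoride for Tamao–Fleming oxidation.

Step 6
Reactants: 6 (7R,8aS)-2,2-dimethyl-7-(prop-1-en-2-yl)-7,8-dihydro-4H-1,3-benzodioxin-6(8aH)-one; 9 benzyl(ethynyl)dimethylsilane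
Product: 11 (6R,7R,8aS)-6-{[benzyl(dimethyl)silyl]ethynyl}-2,2-dimethyl-7-(prop-1-en-2-yl)-6,7,8,8a-tetrahydro-4H-1,3-benzodioxin-6-ol, via lithium silylacetylide 10 (not isolated)
Conditions: 9, n-BuLi, THF, −78 °C; anhydrous CeCl3; then 6, −78 °C; then H2O
Reagents that add atoms: none
Why: 1,2-Addition of a weakly basic alkynylcerium reagent to the enone carbonyl without enolisation of the acidic α-centre; the nucleophile enters axially and anti to the pseudo-axial isopropenyl group, so the alkynyl group ends trans to isopropenyl (6R), the arrangement that the chair transition state of step 8 requires.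

Step 7
Reactants: 11 (6R,7R,8aS)-6-{[benzyl(dimethyl)silyl]ethynyl}-2,2-dimethyl-7-(prop-1-en-2-yl)-6,7,8,8a-tetrahydro-4H-1,3-benzodioxin-6-ol; 12 vinylmagnesium bromide
Product: 14 (6R,7R,8aS)-6-[(1E)-1-[benzyl(dimethyl)silyl]buta-1,3-dien-2-yl]-2,2-dimethyl-7-(prop-1-en-2-yl)-6,7,8,8a-tetrahydro-4H-1,3-benzodioxin-6-ol, via alkenylmagnesium chelate 13 (not isolated)
Conditions: 12 (4 equiv), CuI (0.2 equiv), THF/toluene, 0 to 50 °C; then H2O
Reagents that add atoms: none
Why: Copper-catalysed, alkoxide-directed anti-carbomagnesiation of a propargylic alcohol: vinyl is delivered to the carbinol-proximal alkyne carbon while magnesium ends on the silyl-bearing carbon in a five-membered chelate (α-silyl stabilisation reinforces this regiochemistry), and protonolysis with retention gives the vinylsilane with silicon trans to the carbinol carbon and cis to the new vinyl group.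

Step 8
Reactants: 14 (6R,7R,8aS)-6-[(1E)-1-[benzyl(dimethyl)silyl]buta-1,3-dien-2-yl]-2,2-dimethyl-7-(prop-1-en-2-yl)-6,7,8,8a-tetrahydro-4H-1,3-benzodioxin-6-ol
Product: 17 8β-[benzyl(dimethyl)silyl]-3β,15-(isopropylidenedioxy)-13-norgermacra-1(10)E,4Z,11-trien-6-one, via potassium alkoxide 15 (not isolated), via potassium dienolate 16 (not isolated)
Conditions: KH (1.5 equiv), 18-crown-6 (1.5 equiv), THF, 0 °C to rt (gentle warming if needed); cannulation into AcOH/THF at −78 °C
Reagents that add atoms: none
Why: The potassium alkoxide 15 undergoes an anionic oxy-Cope ([3,3]-sigmatropic) rearrangement of its 3-oxido-1,5-diene unit C8=C7–C6(O−)–C1–C10=C9; the closest known reaction type is the ring expansion of trans-1-alkenyl-2-isopropenylcyclohexenoxides to (E)-cyclodec-5-enones. No ring is closed by cyclisation: the ten-membered carbocycle arises by four-carbon ring expansion, the C8–C9 bond forming as the C1–C6 bond of the cyclohexene breaks, so that the endocyclic cis C4=C5 of the six-membered ring becomes the 4Z alkene. Because the two alkenyl groups are trans, only the chair transition state with the ring bonds C1–C2 and C6–C5 equatorial is available, which fixes C1=C10 as E and, with silicon equatorial on the vinylsilane, transfers the C1 configuration of 14 to C8 (8β-Si). C7 is then set by kinetic protonation of the extended dienolate 16 at its α-carbon from the peripheral face: A(1,3) strain holds C8–H near the enolate plane and the ring bond C8–C9 covers the inner face, so the vinyl group should end cis to silicon (H-7α). The step needs the trans alkenyl arrangement (from step 6), the vinylsilane geometry (from step 7), a β-substituent that cannot leave from the enolate (silicon in place of oxygen) and a cold acidic quench to avoid γ-protonation; the acetonide forces the rearrangement through the less populated half-chair.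

Step 9
Reactants: 17 8β-[benzyl(dimethyl)silyl]-3β,15-(isopropylidenedioxy)-13-norgermacra-1(10)E,4Z,11-trien-6-one
Product: 19 8β-[benzyl(dimethyl)silyl]-3β,15-(isopropylidenedioxy)-13-norgermacra-1(10)E,4Z-diene-6α,12-diol, via bis-borane adduct 18 (not isolated)
Conditions: 9-BBN (2.5 equiv), THF, 0 °C to rt; then 3 M NaOH, 30% H2O2, 0 °C
Reagents that add atoms: hydrogen peroxide (OO); in intermediate 18 only: 9-borabicyclo[3.3.1]nonane (B1C2CCCC1CCC2)
Why: 9-BBN is used in both of its known roles, 1,2-reduction of the enone carbonyl from the exposed (peripheral, Felkin–Anh) face anti to the inward-pointing C7 substituent to give the 6α-oxygen, and anti-Markovnikov hydroboration of the monosubstituted vinyl group (the trisubstituted ring alkenes react far more slowly); alkaline peroxide then oxidises C–B with retention and frees both hydroxyls, while the C–Si bond, not activated by fluoride, persists.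

Step 10
Reactants: 19 8β-[benzyl(dimethyl)silyl]-3β,15-(isopropylidenedioxy)-13-norgermacra-1(10)E,4Z-diene-6α,12-diol
Product: 21 8β-[benzyl(dimethyl)silyl]-3β,15-(isopropylidenedioxy)-13-norgermacra-1(10)E,4Z-dien-6α,12-olide, via lactol 20 (not isolated)
Conditions: TEMPO (0.2 equiv), PhI(OAc)2 (2.5 equiv), CH2Cl2, rt
Reagents that add atoms: none
Why: Nitroxyl-catalysed oxidation is selective for the primary alcohol; the aldehyde is captured by the 6α-hydroxyl as lactol 20, which is oxidised on to the trans-fused γ-lactone (oxidative lactonisation of a 1,4-diol), and since C8 still carries silicon only the 6,12-lactone can form.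

Step 11
Reactants: 21 8β-[benzyl(dimethyl)silyl]-3β,15-(isopropylidenedioxy)-13-norgermacra-1(10)E,4Z-dien-6α,12-olide
Product: 23 8β-hydroxy-3β,15-(isopropylidenedioxy)-13-norgermacra-1(10)E,4Z-dien-6α,12-olide, via fluorosilane 22 (not isolated)
Conditions: TBAF (3 equiv), THF, 0 °C to rt; then KHCO3, 30% H2O2, MeOH, rt to 40 °C
Reagents that add atoms: hydrogen peroxide (OO); in intermediate 22 only: tetrabutylammonium fluoride (CCCC[N+](CCCC)(CCCC)CCCC.[F-])
Why: Tamao–Fleming oxidation: fluoride cleaves the benzyl–silicon bond to the fluorosilane, whose C8–Si bond is then oxidised by buffered hydrogen peroxide with retention of configuration to the 8β-alcohol; the nucleophilic oxidant does not touch the electron-rich alkenes, and the lactone is still saturated at this stage.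

Step 12
Reactants: 23 8β-hydroxy-3β,15-(isopropylidenedioxy)-13-norgermacra-1(10)E,4Z-dien-6α,12-olide
Product: 26 8β-hydroxy-3β,15-(isopropylidenedioxy)germacra-1(10)E,4Z,11(13)-trien-6α,12-olide, via Mannich base 24 (not isolated), via ammonium iodide 25 (not isolated)
Conditions: LiHMDS (2.3 equiv), THF, −78 °C; CH2=NMe2+ I−, −78 to 0 °C; H2O; then MeI, MeOH, rt; then aq NaHCO3, CH2Cl2
Reagents that add atoms: Eschenmoser's salt (C=[N+](C)C.[I-]); in intermediate 25 only: iodomethane (CI)
Why: α-Methylenation of a γ-lactone: the dianion (C8 alkoxide and lactone enolate, kept at −78 °C to suppress translactonisation) undergoes a Mannich reaction with Eschenmoser's salt, and N-methylation followed by Hofmann-type β-elimination unveils the exocyclic alkene, so C11 ceases to be a stereocentre.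

Step 13
Reactants: 26 8β-hydroxy-3β,15-(isopropylidenedioxy)germacra-1(10)E,4Z,11(13)-trien-6α,12-olide; 27 methacrylic anhydride
Product: 28 3β,15-(isopropylidenedioxy)-8β-(methacryloyloxy)germacra-1(10)E,4Z,11(13)-trien-6α,12-olide
Conditions: 27 (2 equiv), Et3N, DMAP (0.2 equiv), CH2Cl2, 0 °C to rt
Reagents that add atoms: none
Why: DMAP-catalysed acylation of the only free hydroxyl (C8), with retention at C8; O3 and O15 remain masked in the acetonide.

Step 14
Reactants: 28 3β,15-(isopropylidenedioxy)-8β-(methacryloyloxy)germacra-1(10)E,4Z,11(13)-trien-6α,12-olide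
Product: 29 3β,15-dihydroxy-8β-(methacryloyloxy)germacra-1(10)E,4Z,11(13)-trien-6α,12-olide
Conditions: AcOH/H2O/THF 3:1:1, 40 °C
Reagents that add atoms: none
Why: Mild acid hydrolysis of the isopropylidene acetal; it is done before the epoxide is introduced because a 3-hydroxy-1(10)-epoxide would suffer transannular opening under acid, and both esters tolerate aqueous acetic acid.

Step 15
Reactants: 29 3β,15-dihydroxy-8β-(methacryloyloxy)germacra-1(10)E,4Z,11(13)-trien-6α,12-olide
Product: 30 1β,10α-epoxy-3β,15-dihydroxy-8β-(methacryloyloxy)germacra-4Z,11(13)-dien-6α,12-olide (CNP0496616.1)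
Conditions: mCPBA (1.05 equiv), NaHCO3, CH2Cl2, −20 to 0 °C
Reagents that add atoms: 3-chloroperoxybenzoic acid (OOC(=O)c1cccc(Cl)c1)
Why: Prilezhaev epoxidation: the strained, electron-rich E-trisubstituted C1=C10 alkene reacts first, while C4=C5 (three allylic oxygens) and the two acrylate alkenes are electron-poor; the E alkene gives the trans epoxide stereospecifically, and attack on the outer face of the ground-state conformer of this heliangolide (C14 on the β face) should give the 1β,10α (1R,10R) epoxide, with bicarbonate keeping the 3-hydroxyl from opening it.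

**Compound list**

1 | 2-(hydroxymethyl)-4-methoxyphenol | COc1ccc(O)c(CO)c1 | starting material
2 | 2-(hydroxymethyl)-4,4-dimethoxycyclohexa-2,5-dien-1-one | O=C1C=CC(OC)(OC)C=C1CO | intermediate
3 | isopropenylboronic acid pinacol ester | CC(=C)B1OC(C)(C)C(C)(C)O1 | starting material
4 | (5R)-2-(hydroxymethyl)-4,4-dimethoxy-5-(prop-1-en-2-yl)cyclohex-2-en-1-one | CC(=C)[C@H]1CC(=O)C(CO)=CC1(OC)OC | intermediate
5 | (1S,5R)-2-(hydroxymethyl)-4,4-dimethoxy-5-(prop-1-en-2-yl)cyclohex-2-en-1-ol | CC(=C)[C@H]1C[C@H](O)C(CO)=CC1(OC)OC | intermediate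
6 | (7R,8aS)-2,2-dimethyl-7-(prop-1-en-2-yl)-7,8-dihydro-4H-1,3-benzodioxin-6(8aH)-one | CC(=C)[C@H]1C[C@@H]2OC(C)(C)OCC2=CC1=O | intermediate
7 | benzylchlorodimethylsilane | C[Si](C)(Cl)Cc1ccccc1 | starting material
8 | ethynylmagnesium bromide | C#C[Mg]Br | starting material
9 | benzyl(ethynyl)dimethylsilane | C#C[Si](C)(C)Cc1ccccc1 | intermediate
10 | lithium [benzyl(dimethyl)silyl]acetylide | [Li]C#C[Si](C)(C)Cc1ccccc1 | intermediate
11 | (6R,7R,8aS)-6-{[benzyl(dimethyl)silyl]ethynyl}-2,2-dimethyl-7-(prop-1-en-2-yl)-6,7,8,8a-tetrahydro-4H-1,3-benzodioxin-6-ol | CC(=C)[C@H]1C[C@@H]2OC(C)(C)OCC2=C[C@]1(O)C#C[Si](C)(C)Cc1ccccc1 | intermediate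
12 | vinylmagnesium bromide | C=C[Mg]Br | starting material
13 | cyclic alkenylmagnesium alkoxide from 11 (Mg bridges O6 and the silyl-bearing carbon C8; vinyl on C7) | CC(=C)[C@H]1C[C@@H]2OC(C)(C)OCC2=C[C@@]13O[Mg]C([Si](C)(C)Cc4ccccc4)=C3C=C | intermediate
14 | (6R,7R,8aS)-6-[(1E)-1-[benzyl(dimethyl)silyl]buta-1,3-dien-2-yl]-2,2-dimethyl-7-(prop-1-en-2-yl)-6,7,8,8a-tetrahydro-4H-1,3-benzodioxin-6-ol | CC(=C)[C@H]1C[C@@H]2OC(C)(C)OCC2=C[C@]1(O)/C(C=C)=C/[Si](C)(C)Cc1ccccc1 | intermediate
15 | potassium alkoxide of 14 | CC(=C)[C@H]1C[C@@H]2OC(C)(C)OCC2=C[C@]1([O-])/C(C=C)=C/[Si](C)(C)Cc1ccccc1.[K+] | intermediate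
16 | potassium dienolate of 17 (O–C6=C7–C11=C12; C5 and C8 trans across C6=C7) | C[Si](C)(Cc1ccccc1)[C@@H]1C/C(C)=C/C[C@@H]3OC(C)(C)OC/C3=C/C([O-])=C1\C=C.[K+] | intermediate
17 | 8β-[benzyl(dimethyl)silyl]-3β,15-(isopropylidenedioxy)-13-norgermacra-1(10)E,4Z,11-trien-6-one (H-7α) | C[Si](C)(Cc1ccccc1)[C@@H]1C/C(C)=C/C[C@@H]3OC(C)(C)OC/C3=C/C(=O)[C@@H]1C=C | intermediate
18 | bis-borane adduct of 17 (O6–B and C12–B, each boron part of a 9-BBN unit) | C[Si](C)(Cc1ccccc1)[C@@H]1C/C(C)=C/C[C@@H]3OC(C)(C)OC/C3=C/[C@@H](OB4C5CCCC4CCC5)[C@@H]1CCB1C2CCCC1CCC2 | intermediate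
19 | 8β-[benzyl(dimethyl)silyl]-3β,15-(isopropylidenedioxy)-13-norgermacra-1(10)E,4Z-diene-6α,12-diol | C[Si](C)(Cc1ccccc1)[C@@H]1C/C(C)=C/C[C@@H]3OC(C)(C)OC/C3=C/[C@@H](O)[C@@H]1CCO | intermediate
20 | 6α,12-lactol of 19 (C12 hemiacetal, both epimers) | C[Si](C)(Cc1ccccc1)[C@@H]1C/C(C)=C/C[C@@H]3OC(C)(C)OC/C3=C/[C@H]2OC(O)C[C@@H]21 | intermediate
21 | 8β-[benzyl(dimethyl)silyl]-3β,15-(isopropylidenedioxy)-13-norgermacra-1(10)E,4Z-dien-6α,12-olide | C[Si](C)(Cc1ccccc1)[C@@H]1C/C(C)=C/C[C@@H]3OC(C)(C)OC/C3=C/[C@H]2OC(=O)C[C@@H]21 | intermediate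
22 | 8β-[fluoro(dimethyl)silyl] analogue of 21 | C[Si](C)(F)[C@@H]1C/C(C)=C/C[C@@H]3OC(C)(C)OC/C3=C/[C@H]2OC(=O)C[C@@H]21 | intermediate
23 | 8β-hydroxy-3β,15-(isopropylidenedioxy)-13-norgermacra-1(10)E,4Z-dien-6α,12-olide | O[C@@H]1C/C(C)=C/C[C@@H]3OC(C)(C)OC/C3=C/[C@H]2OC(=O)C[C@@H]21 | intermediate
24 | 11-[(dimethylamino)methyl] derivative of 23 (C11 epimers) | O[C@@H]1C/C(C)=C/C[C@@H]3OC(C)(C)OC/C3=C/[C@H]2OC(=O)C(CN(C)C)[C@@H]21 | intermediate
25 | 11-[(trimethylammonio)methyl] derivative of 23, iodide | O[C@@H]1C/C(C)=C/C[C@@H]3OC(C)(C)OC/C3=C/[C@H]2OC(=O)C(C[N+](C)(C)C)[C@@H]21.[I-] | intermediate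
26 | 8β-hydroxy-3β,15-(isopropylidenedioxy)germacra-1(10)E,4Z,11(13)-trien-6α,12-olide | O[C@@H]1C/C(C)=C/C[C@@H]3OC(C)(C)OC/C3=C/[C@H]2OC(=O)C(=C)[C@@H]21 | intermediate
27 | methacrylic anhydride | CC(=C)C(=O)OC(=O)C(C)=C | starting material
28 | 3β,15-(isopropylidenedioxy)-8β-(methacryloyloxy)germacra-1(10)E,4Z,11(13)-trien-6α,12-olide | C=C(C)C(=O)O[C@@H]1C/C(C)=C/C[C@@H]3OC(C)(C)OC/C3=C/[C@H]2OC(=O)C(=C)[C@@H]21 | intermediate
29 | 3β,15-dihydroxy-8β-(methacryloyloxy)germacra-1(10)E,4Z,11(13)-trien-6α,12-olide | C=C(C)C(=O)O[C@@H]1C/C(C)=C/C[C@H](O)/C(CO)=C\[C@H]2OC(=O)C(=C)[C@@H]21 | intermediate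
30 | 1β,10α-epoxy-3β,15-dihydroxy-8β-(methacryloyloxy)germacra-4Z,11(13)-dien-6α,12-olide, (1R,3S,6R,7R,8R,10R), CNP0496616.1 | C=C(C)C(=O)O[C@@H]1C[C@@]2(C)O[C@@H]2C[C@H](O)/C(CO)=C\[C@H]2OC(=O)C(=C)[C@@H]21 | target

**Totals**

Total step count: 15. Longest linear sequence: 14 steps (steps 1–4 and 6–15; step 5 prepares the silylacetylene).

**Steps most likely to fail**

Step 8. The rearrangement itself may be slowed by the acetonide-locked half-chair, and the proton may then enter the dienolate on the inner face or at C12, giving the C7 epimer or the conjugated ethylidene ketone; an error at C7 carries through to the lactone.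

Step 7. The vinyl Grignard reagent may fail to add across the hindered, silyl-capped alkyne next to a quaternary carbinol, or may add without the anti sense, so that the dienylsilane geometry is lost. The fallback sets out from 11 and comes back at 14. Ruthenium-catalysed, hydroxyl-directed trans-hydrostannation (Bu3SnH, [Cp*RuCl]4, CH2Cl2) should place tin on the carbinol-proximal carbon and hydrogen anti to it on the silyl-bearing carbon, giving the α-stannyl vinylsilane F1. A Stille coupling with vinyl bromide (Pd2(dba)3, AsPh3, CuI, DMF) then replaces tin by vinyl with retention to give 14.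

Step 3. The inherent bias of the ring (hydride anti to the isopropenyl-bearing side, leading to the cis alcohol) opposes the catalyst, so facial selectivity at C3 may be poor. The fallback sets out from 4 and comes back at 5. It accepts substrate control and then inverts the centre. Luche reduction (NaBH4, CeCl3, MeOH, −78 °C) should give the cis diol F2. The primary hydroxyl is acetylated selectively (AcCl, 2,4,6-collidine, −78 °C) to the monoacetate F3. Mitsunobu reaction with 4-nitrobenzoic acid (DIAD, PPh3) should give the inverted diester F4, and methanolysis of both esters (K2CO3, MeOH) returns 5.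

**Further compounds**

F1 | step 7 | 6-[(Z)-2-[benzyl(dimethyl)silyl]-1-(tributylstannyl)ethenyl] carbinol (Sn cis to Si), ring configuration as in 11 | CC(=C)[C@H]1C[C@@H]2OC(C)(C)OCC2=C[C@]1(O)/C(=C/[Si](C)(C)Cc1ccccc1)[Sn](CCCC)(CCCC)CCCC
F2 | step 3 | (1R,5R)-2-(hydroxymethyl)-4,4-dimethoxy-5-(prop-1-en-2-yl)cyclohex-2-en-1-ol | CC(=C)[C@H]1C[C@@H](O)C(CO)=CC1(OC)OC
F3 | step 3 | primary acetate of F2 | CC(=C)[C@H]1C[C@@H](O)C(COC(C)=O)=CC1(OC)OC
F4 | step 3 | (1S,5R)-2-(acetoxymethyl)-4,4-dimethoxy-5-(prop-1-en-2-yl)cyclohex-2-en-1-yl 4-nitrobenzoate | CC(=C)[C@H]1C[C@H](OC(=O)c2ccc(cc2)[N+](=O)[O-])C(COC(C)=O)=CC1(OC)OC
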